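Take a percentage point per minute as the unit: double product gains at some number of them, and that gain, divided by the rate at which single product turns into double product, here called the turnover rate, estimates how much single product stands in a flask. So two rates are compared, an early one and a late one.

common to all: substrate 38 mM
- north-west: partner 65 mM; run made earlier
- south: partner 170 mM; run made earlier
- cedar: partner 76.0 mM; time 30 min
- maple: partner 114 mM; time 30 min
- alder: partner 57.0 mM; time 30 min

- north-west (time / min: double product / %, substrate / %): 4.00: 1.0, 89.2; 10.0: 3.2, 72.9; 20.0: 9.0, 52.5; 30.0: 13.7, 39.0
- south (time / min: double product / %, substrate / %): 2.50: 2.2, 83.2; 6.00: 9.3, 62.7; 12.0: 22.6, 39.0; 30.0: 49.3, 11.4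

(scatter of a reading: 0.3 percentage points)

- which of these holds the largest part of the substrate at the end of cedar (single product / substrate / double product)
- which of these holds the largest part of the substrate at the end of maple (single product / substrate / double product)
- which of these holds the largest part of the substrate at the end of alder (single product / substrate / double product)
- double product at the end of alder, in percent of the substrate charged

Call the gap what substrate and double product leave unaccounted, and treat it as single product early in the south run, between 2.50 min and 6.00 min:

turnover rate = 7.1 percentage points in 3.50 min ÷ average gap 21.3% = 0.0952 min⁻¹

This turnover rate, a pseudo-first-order constant, is scaled here in proportion to the partner charged, which gives 0.0364 min⁻¹ for the north-west run. Now divide the late gains, from 12.0 min on in south and 20.0 min on in north-west: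

south: 27 points in 18.0 min ÷ 0.0952 min⁻¹ = 15.6%

north-west: 4.7 points in 10.0 min ÷ 0.0364 min⁻¹ = 12.9%

Both levels are smaller than the gaps at the last readings, 39.3% in south and 47.3% in north-west, so do not read the gap as single product at the end.

Scaling the north-west run gives substrate of 43.8% in alder, 33.3% in cedar and 19.2% in maple. A partner order of 1.33, read off the last readings of both runs, gives double product of 11.5%, 16.9% and 29.0% in the same order of flasks. Expect substrate to lead in alder and cedar, and double product in maple.

The forecast, unlike this reckoning, names single product for cedar, single product for maple and single product for alder, with 11% double product in alder, and says of single product: “It leads in all three runs, though only narrowly in alder”.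

Alder gives 11.0% double product, and its largest part is substrate, at 43.1%; cedar's largest part is substrate, at 33.8%, and maple's is double product, at 31.2%.

    substrate + partner → single product + released group (k = 0.424 M⁻¹ min⁻¹)
    partner + single product → double product + released group (k = 0.729 M⁻¹ min⁻¹)
    substrate + single product → side product (k = 1.99 M⁻¹ min⁻¹)

Alder's side product stands at 32.7%, counted with the two substrates each holds, beside 13.1% single product. Dividing alder's gain of 6 points from 15.0 min to 30.0 min by the scaled turnover rate gives 12.6%. In cedar the same division gives 14.5%, and cedar holds 14.4% single product at 30.0 min.

All runs are simulated with constants of no real substance; scatter was added.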